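## Analysis of the target

Target 23 is 5,7-dihydroxy-2-(4-hydroxy-2,5-dimethoxyphenyl)-6-methoxy-4H-chromen-4-one, a flavone. Benzo ring A (C4a, C5 to C8, C8a) is fused to the 4-pyranone ring C (O1, C2, C3, C4), and aryl ring B sits on C2. Ring A carries OH at C5, OMe at C6, OH at C7 and H at C8; ring B carries OMe at C2' and C5' and OH at C4'. There is no stereocentre and no stereogenic double bond, so every selectivity question is one of regiochemistry or chemoselectivity. The sensitive groups are three free phenols on electron-rich rings, the reducible C2–C3 enone of ring C, and the 5-hydroxy-4-keto unit, which under strong acid can open and reclose ring C on the other ortho oxygen (Wessely–Moser isomerisation to the 8-methoxy series). The main difficulty is that C4a is flanked by two oxygens, at C5 and at C8a, and ring C must close on the C8a oxygen only. In addition, three of the six ether oxygens must end as phenols and three as methyl ethers, so phenol protection has to be planned from the first step. The strategy rests on the chain C4–C3–C2: it has the oxidation pattern of a 1,3-diketone, which a 3,5-diarylisoxazole stores, with C4 supplied by a nitrile oxide on ring A and C3–C2 by a terminal alkyne on ring B.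

## Retrosynthetic reasoning

23 from 22. The three phenols are uncovered last by cleaving three benzyl ethers. Benzyl is chosen because its removal is neutral and reductive, so the finished 5-hydroxyflavone never meets strong acid or base.

22 from 20 through 21. Ring C is cut at O1–C2. The forward reaction is acid-mediated cyclodehydration of hydroxy diketone 21, which arises in the same flask from enaminone 20 by loss of the methoxymethyl group and hydrolysis of the nitrogen. Only the C8a oxygen carries the acid-labile acetal; the C5 oxygen stays benzylated. The closure can therefore only give the 6-methoxy series.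

20 from 19. The enaminone is the ring-opened form of isoxazole 19; the N–O bond is cut reductively. The isoxazole keeps the diketone inert and non-enolisable until both aryl rings are in place.

19 from 18 and 17. This is the key disconnection: the C3–C4 bond and the O–C2 bond are cut together, giving nitrile oxide 18 (ring A plus C4) and alkyne 17 (ring B plus C3–C2). Cutting here joins two fully substituted arenes without strong base. It avoids a Claisen-type acylation of a di-ortho-substituted, electron-rich aryl ketone, and no free ortho phenol has to be carried through the coupling. The forward reaction has to deliver the 3,5-isomer and must outrun dimerisation of 18.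

18 from 10, 9 and 7. The nitrile oxide comes from aldoxime 10 by oxidation, and the oxime from aldehyde 9. The formyl carbon of 9 is introduced by directed ortho-metalation of 7. Since 7 is symmetric, its two ring C–H positions are equivalent and each lies between the acetal and a benzyl ether, so only one aldehyde can form.

7 from 6, 4, 3, 2 and 1. The acetal is put on phenol 6. That phenol comes from aldehyde 4 by Baeyer–Villiger oxidation, 4 from ester 2 through alcohol 3, and 2 by benzylation of 1. Commercial 1 already has the methyl ether between two free hydroxyls, which is exactly the C5/C6/C7 pattern of ring A.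

17 from 16, 14, 13 and 11. The alkyne is made by one-carbon homologation of aldehyde 16. The aldehyde is placed by Vilsmeier–Haack formylation of 14 para to the benzyloxy group, and 14 comes from phenol 13, the Dakin-type oxidation product of commercial 11.

## Alternatives that were turned down

Alternative 1: Ring A is built de novo and its C4a–C8a bond is formed last.
- Key step: heating cyclobutenone A1, methyl 3-methoxy-3-[1-methoxy-4-oxo-2-(propan-2-yloxy)cyclobut-2-en-1-yl]prop-2-enoate, opens it to a dienylketene. Six-electron electrocyclisation and tautomerisation then give salicylate A2, methyl 6-hydroxy-2,3-dimethoxy-4-(propan-2-yloxy)benzoate.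
- For: the C8a oxygen is born free and already distinguished from all others, the ester at C4a is ready for acylation chemistry, and the substitution pattern follows from the connectivity of A1 without any directing-group question.
- Against: a benzene ring is constructed that can be bought with the right oxygen triad (compound 1). A1 is not an article of commerce and needs several steps of four-membered-ring chemistry. A2 carries a methyl ether on the future C5 oxygen and an isopropyl ether on the C7 oxygen, so a late selective dealkylation is needed beside three methyl ethers that must stay. Ring C also still has to be made by a separate acylation and cyclodehydration on a hindered benzoate.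
- Comparison: it is stronger in how the C8a oxygen is differentiated. The chosen route offers purchasable arenes, a convergent union and no late demethylation.

Alternative 2: Ring A is folded from a polyketide chain attached to a preformed ring C.
- Key step: a lithium amide base converts pyranone A3, methyl 4-{6-[4-(benzyloxy)-2,5-dimethoxyphenyl]-4-oxo-4H-pyran-2-yl}-2-methoxy-3-oxobutanoate, into its extended enolate. C4a attacks the ester carbonyl to form C4a–C5, and tautomerisation gives A4, 2-[4-(benzyloxy)-2,5-dimethoxyphenyl]-5,7-dihydroxy-6-methoxy-4H-chromen-4-one.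
- For: O1 is fixed before ring A exists, so the 6-methoxy versus 8-methoxy problem cannot arise. The 5- and 7-hydroxyls appear unprotected, and only one benzyl group is left to remove. On protecting-group economy it is clearly stronger.
- Against: the most acidic proton of A3 lies between the ketone and the ester. Its enolate is unproductive and deactivates the very carbonyl that must be attacked, so a polyanion is needed. The pyranone is open to nucleophilic ring opening, and A3 is a sensitive polycarbonyl compound that takes a long sequence to make.
- Comparison: the risk sits in a folding step on a fragile substrate. The chosen route spends more steps on protection but each bond-forming event is a well-behaved reaction.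

Alternative 3: Ring C is closed at the aryl carbon–oxygen bond O1–C8a.
- Key step: the enol oxygen of bromo diketone A5, 1-[2-bromo-5-methoxy-4,6-bis(methoxymethoxy)phenyl]-3-[4-(benzyloxy)-2,5-dimethoxyphenyl]propane-1,3-dione, is arylated intramolecularly under copper catalysis with a diamine ligand and base. This gives A6, 2-[4-(benzyloxy)-2,5-dimethoxyphenyl]-6-methoxy-5,7-bis(methoxymethoxy)-4H-chromen-4-one.
- For: the site of closure is set by the bromine, so ring A needs no orthogonal pair of protecting groups. On regiocontrol it is at least as strong as the chosen route, and the step count is similar.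
- Against: A5 requires a Claisen condensation between two hindered, electron-rich partners. The copper step must insert into an electron-rich aryl bromide next to an enolised diketone that binds copper well. Two deprotection steps of different type follow.
- Comparison: the chosen route joins the rings without base or a coupling catalyst and keeps the diketone masked until the last acid step.

Key step: step 12

Assumption: aldoxime 10 is drawn as the E isomer expected for a hindered aryl aldoxime; the Z isomer would be oxidised to the same nitrile oxide 18.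

## Route

Step 1
Reactants: 1 methyl 3,5-dihydroxy-4-methoxybenzoate
Product: 2 methyl 3,5-bis(benzyloxy)-4-methoxybenzoate
Conditions: BnBr, K2CO3, DMF, 60 °C
Reagents that add atoms: benzyl bromide, BrCc1ccccc1
Why: Williamson ether synthesis on two equivalent phenols; the methyl ester and the methyl ether are inert to carbonate and benzyl bromide.

Step 2
Reactants: 2 methyl 3,5-bis(benzyloxy)-4-methoxybenzoate
Product: 3 [3,5-bis(benzyloxy)-4-methoxyphenyl]methanol
Conditions: LiAlH4, THF, 0 °C to rt
Reagents that add atoms: none
Why: Hydride reduction of an aryl ester to the benzylic alcohol; aryl benzyl and methyl ethers do not react with LiAlH4.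

Step 3
Reactants: 3 [3,5-bis(benzyloxy)-4-methoxyphenyl]methanol
Product: 4 3,5-bis(benzyloxy)-4-methoxybenzaldehyde
Conditions: MnO2, CH2Cl2, rt
Reagents that add atoms: none
Why: Activated MnO2 oxidises benzylic alcohols selectively to aldehydes and stops there.

Step 4
Reactants: 4 3,5-bis(benzyloxy)-4-methoxybenzaldehyde
Product: 6 3,5-bis(benzyloxy)-4-methoxyphenol, via formate 5 (not isolated)
Conditions: mCPBA, CH2Cl2, 0 °C to rt; aq. NaHCO3 wash; then K2CO3 (cat.), MeOH, rt
Reagents that add atoms: 3-chloroperoxybenzoic acid, OOC(=O)c1cccc(Cl)c1
Why: Baeyer–Villiger (Dakin-type) oxidation; in the Criegee adduct the trialkoxyaryl group should migrate in preference to hydride, as with 3,4,5-trialkoxybenzaldehydes, and the aryl formate 5 is cleaved by methanolysis.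

Step 5
Reactants: 6 3,5-bis(benzyloxy)-4-methoxyphenol
Product: 7 1,3-bis(benzyloxy)-2-methoxy-5-(methoxymethoxy)benzene
Conditions: MOMCl, iPr2NEt, CH2Cl2, 0 °C to rt
Reagents that add atoms: chloromethyl methyl ether, COCCl
Why: O-alkylation of the phenol to the acetal; this marks the oxygen that becomes O1 with the only acid-labile group on ring A and installs a strong metalation-directing group.

Step 6
Reactants: 7 1,3-bis(benzyloxy)-2-methoxy-5-(methoxymethoxy)benzene
Product: 9 2,4-bis(benzyloxy)-3-methoxy-6-(methoxymethoxy)benzaldehyde, via aryllithium 8 (not isolated)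
Conditions: n-BuLi, THF, −20 to 0 °C; DMF, −78 °C to rt; H2O
Reagents that add atoms: N,N-dimethylformamide, CN(C)C=O
Why: Directed ortho-metalation; the ring C–H between the acetal and a benzyloxy group is the most acidic position and is chelated by both oxygens, the two such positions are equivalent by symmetry, and the aryllithium is formylated by DMF.

Step 7
Reactants: 9 2,4-bis(benzyloxy)-3-methoxy-6-(methoxymethoxy)benzaldehyde
Product: 10 (E)-2,4-bis(benzyloxy)-3-methoxy-6-(methoxymethoxy)benzaldehyde oxime
Conditions: NH2OH·HCl, NaOAc, EtOH/H2O, rt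
Reagents that add atoms: hydroxylamine hydrochloride, Cl.NO
Why: Condensation of the aldehyde with hydroxylamine to the aldoxime; the acetate buffer keeps the medium mild enough for the methoxymethyl acetal.

Step 8
Reactants: 11 2,5-dimethoxybenzaldehyde
Product: 13 2,5-dimethoxyphenol, via formate 12 (not isolated)
Conditions: mCPBA, CH2Cl2, rt; aq. NaHCO3 wash; then K2CO3 (cat.), MeOH, rt
Reagents that add atoms: 3-chloroperoxybenzoic acid, OOC(=O)c1cccc(Cl)c1
Why: Baeyer–Villiger (Dakin-type) oxidation; the ortho methoxy group favours aryl migration, and methanolysis of formate 12 releases the phenol.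

Step 9
Reactants: 13 2,5-dimethoxyphenol
Product: 14 2-(benzyloxy)-1,4-dimethoxybenzene
Conditions: BnBr, K2CO3, acetone, reflux
Reagents that add atoms: benzyl bromide, BrCc1ccccc1
Why: Williamson ether synthesis on the single phenol.

Step 10
Reactants: 14 2-(benzyloxy)-1,4-dimethoxybenzene
Product: 16 4-(benzyloxy)-2,5-dimethoxybenzaldehyde, via iminium chloride 15 (not isolated)
Conditions: POCl3, DMF, 0 to 60 °C; then ice-water
Reagents that add atoms: N,N-dimethylformamide, CN(C)C=O; water, O
Why: Vilsmeier–Haack formylation; the chloroiminium electrophile attacks para to the benzyloxy group and ortho to a methoxy group, the unhindered doubly activated position, as 1,2,4-trialkoxybenzenes do, and the iminium salt 15 is hydrolysed on work-up.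

Step 11
Reactants: 16 4-(benzyloxy)-2,5-dimethoxybenzaldehyde
Product: 17 1-(benzyloxy)-4-ethynyl-2,5-dimethoxybenzene
Conditions: dimethyl (1-diazo-2-oxopropyl)phosphonate, K2CO3, MeOH/THF, 0 °C to rt
Reagents that add atoms: dimethyl (1-diazo-2-oxopropyl)phosphonate, COP(=O)(OC)C(=[N+]=[N-])C(C)=O
Why: Ohira–Bestmann variant of the Seyferth–Gilbert homologation; methanolysis releases the diazomethylphosphonate anion, which olefinates the aldehyde, and loss of N2 with 1,2-hydrogen shift gives the terminal alkyne under conditions that leave the benzyl ether alone.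

Step 12
Reactants: 10 (E)-2,4-bis(benzyloxy)-3-methoxy-6-(methoxymethoxy)benzaldehyde oxime; 17 1-(benzyloxy)-4-ethynyl-2,5-dimethoxybenzene
Product: 19 3-[2,4-bis(benzyloxy)-3-methoxy-6-(methoxymethoxy)phenyl]-5-[4-(benzyloxy)-2,5-dimethoxyphenyl]isoxazole, via nitrile oxide 18 (not isolated)
Conditions: PhI(OAc)2, 17, MeOH/CH2Cl2, 0 °C to rt; then toluene, 80 °C
Reagents that add atoms: none
Why: The oxime hydroxyl exchanges for acetate on the trivalent iodine of PhI(OAc)2, and loss of iodobenzene and acetic acid gives nitrile oxide 18, which is shielded by its two ortho alkoxy groups and should persist in solution instead of dimerising to the furoxan. On warming with 17 it undergoes a concerted, asynchronous (3+2) cycloaddition (Huisgen 1,3-dipolar cycloaddition) in which the nitrile oxide carbon bonds to the terminal alkyne carbon (the future C3–C4 bond) and the oxygen to the aryl-bearing carbon (the future O–C2 bond). The five-membered ring is thus closed by cycloaddition in a single step, both bonds forming on the same face of each component, and it is aromatic as formed, so no later oxidation or elimination is needed. No stereocentre is created. The step needs 3,5- over 3,4-regioselectivity, and the terminal alkyne secures it: its unsubstituted carbon is the less hindered partner for the crowded nitrile oxide carbon and carries the larger frontier-orbital coefficient of an arylacetylene. It also needs a chemoselective oxidant: every phenol is capped, so PhI(OAc)2 has no site for dearomatisation, no strong acid is added, so the acetal survives, and an N-halo oxidant is avoided because it would halogenate the free ring A position between two alkoxy groups. The closest known reaction type is the oxidation of aryl aldoximes with trivalent iodine reagents to nitrile oxides and their cycloaddition to terminal alkynes giving 3,5-disubstituted isoxazoles.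

Step 13
Reactants: 19 3-[2,4-bis(benzyloxy)-3-methoxy-6-(methoxymethoxy)phenyl]-5-[4-(benzyloxy)-2,5-dimethoxyphenyl]isoxazole
Product: 20 (Z)-3-amino-3-[2,4-bis(benzyloxy)-3-methoxy-6-(methoxymethoxy)phenyl]-1-[4-(benzyloxy)-2,5-dimethoxyphenyl]prop-2-en-1-one
Conditions: Mo(CO)6, MeCN/H2O, 80 °C
Reagents that add atoms: none
Why: Reductive isoxazole ring opening; Mo(CO)6 binds nitrogen and cleaves the weak N–O bond, and water protonates the fragments to the Z β-amino enone held by an N–H···O hydrogen bond, while benzyl ethers and the acetal are inert to this neutral reductant, unlike under catalytic hydrogenation.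

Step 14
Reactants: 20 (Z)-3-amino-3-[2,4-bis(benzyloxy)-3-methoxy-6-(methoxymethoxy)phenyl]-1-[4-(benzyloxy)-2,5-dimethoxyphenyl]prop-2-en-1-one
Product: 22 5,7-bis(benzyloxy)-2-[4-(benzyloxy)-2,5-dimethoxyphenyl]-6-methoxy-4H-chromen-4-one, via hydroxy diketone 21 (not isolated)
Conditions: 3 M aq. HCl, THF, 60 °C
Reagents that add atoms: water, O
Why: Aqueous acid cleaves the methoxymethyl acetal and hydrolyses the vinylogous amide to hydroxy diketone 21, whose freed C8a phenol adds to the ring B carbonyl and dehydrates to the 4-pyranone (the cyclodehydration that ends a Baker–Venkataraman flavone synthesis); the other ortho oxygen is still a benzyl ether, so only the 6-methoxy isomer can form.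

Step 15
Reactants: 22 5,7-bis(benzyloxy)-2-[4-(benzyloxy)-2,5-dimethoxyphenyl]-6-methoxy-4H-chromen-4-one
Product: 23 5,7-dihydroxy-2-(4-hydroxy-2,5-dimethoxyphenyl)-6-methoxy-4H-chromen-4-one
Conditions: H2 (1 atm), 10% Pd/C, EtOAc/MeOH, rt
Reagents that add atoms: none
Why: Catalytic hydrogenolysis of three aryl benzyl ethers; the C2–C3 double bond is a doubly aryl-conjugated vinylogous ester and should be reduced far more slowly, so the reaction is stopped once the benzyl ethers are consumed.

## Compound list

1 | methyl 3,5-dihydroxy-4-methoxybenzoate | COC(=O)c1cc(O)c(OC)c(O)c1 | starting material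
2 | methyl 3,5-bis(benzyloxy)-4-methoxybenzoate | COC(=O)c1cc(OCc2ccccc2)c(OC)c(OCc2ccccc2)c1 | intermediate
3 | [3,5-bis(benzyloxy)-4-methoxyphenyl]methanol | OCc1cc(OCc2ccccc2)c(OC)c(OCc2ccccc2)c1 | intermediate
4 | 3,5-bis(benzyloxy)-4-methoxybenzaldehyde | O=Cc1cc(OCc2ccccc2)c(OC)c(OCc2ccccc2)c1 | intermediate
5 | 3,5-bis(benzyloxy)-4-methoxyphenyl formate | O=COc1cc(OCc2ccccc2)c(OC)c(OCc2ccccc2)c1 | intermediate (not isolated)
6 | 3,5-bis(benzyloxy)-4-methoxyphenol | Oc1cc(OCc2ccccc2)c(OC)c(OCc2ccccc2)c1 | intermediate
7 | 1,3-bis(benzyloxy)-2-methoxy-5-(methoxymethoxy)benzene | COCOc1cc(OCc2ccccc2)c(OC)c(OCc2ccccc2)c1 | intermediate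
8 | [2,4-bis(benzyloxy)-3-methoxy-6-(methoxymethoxy)phenyl]lithium | [Li]c1c(OCOC)cc(OCc2ccccc2)c(OC)c1OCc1ccccc1 | intermediate (not isolated)
9 | 2,4-bis(benzyloxy)-3-methoxy-6-(methoxymethoxy)benzaldehyde | COCOc1cc(OCc2ccccc2)c(OC)c(OCc2ccccc2)c1C=O | intermediate
10 | (E)-2,4-bis(benzyloxy)-3-methoxy-6-(methoxymethoxy)benzaldehyde oxime | COCOc1cc(OCc2ccccc2)c(OC)c(OCc2ccccc2)c1/C=N/O | intermediate
11 | 2,5-dimethoxybenzaldehyde | COc1ccc(OC)c(C=O)c1 | starting material
12 | 2,5-dimethoxyphenyl formate | COc1ccc(OC)c(OC=O)c1 | intermediate (not isolated)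
13 | 2,5-dimethoxyphenol | COc1ccc(OC)c(O)c1 | intermediate
14 | 2-(benzyloxy)-1,4-dimethoxybenzene | COc1ccc(OC)c(OCc2ccccc2)c1 | intermediate
15 | N-{[4-(benzyloxy)-2,5-dimethoxyphenyl]methylidene}-N-methylmethanaminium chloride | C[N+](C)=Cc1cc(OC)c(OCc2ccccc2)cc1OC.[Cl-] | intermediate (not isolated)
16 | 4-(benzyloxy)-2,5-dimethoxybenzaldehyde | COc1cc(OCc2ccccc2)c(OC)cc1C=O | intermediate
17 | 1-(benzyloxy)-4-ethynyl-2,5-dimethoxybenzene | COc1cc(OCc2ccccc2)c(OC)cc1C#C | intermediate
18 | 2,4-bis(benzyloxy)-3-methoxy-6-(methoxymethoxy)benzonitrile oxide | COCOc1cc(OCc2ccccc2)c(OC)c(OCc2ccccc2)c1C#[N+][O-] | intermediate (not isolated)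
19 | 3-[2,4-bis(benzyloxy)-3-methoxy-6-(methoxymethoxy)phenyl]-5-[4-(benzyloxy)-2,5-dimethoxyphenyl]isoxazole | COCOc1cc(OCc2ccccc2)c(OC)c(OCc2ccccc2)c1-c1cc(-c2cc(OC)c(OCc3ccccc3)cc2OC)on1 | intermediate
20 | (Z)-3-amino-3-[2,4-bis(benzyloxy)-3-methoxy-6-(methoxymethoxy)phenyl]-1-[4-(benzyloxy)-2,5-dimethoxyphenyl]prop-2-en-1-one | COCOc1cc(OCc2ccccc2)c(OC)c(OCc2ccccc2)c1/C(N)=C/C(=O)c1cc(OC)c(OCc2ccccc2)cc1OC | intermediate
21 | 1-[2,4-bis(benzyloxy)-6-hydroxy-3-methoxyphenyl]-3-[4-(benzyloxy)-2,5-dimethoxyphenyl]propane-1,3-dione | COc1c(OCc2ccccc2)cc(O)c(C(=O)CC(=O)c2cc(OC)c(OCc3ccccc3)cc2OC)c1OCc1ccccc1 | intermediate (not isolated)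
22 | 5,7-bis(benzyloxy)-2-[4-(benzyloxy)-2,5-dimethoxyphenyl]-6-methoxy-4H-chromen-4-one | COc1cc(-c2cc(=O)c3c(OCc4ccccc4)c(OC)c(OCc4ccccc4)cc3o2)c(OC)cc1OCc1ccccc1 | intermediate
23 | 5,7-dihydroxy-2-(4-hydroxy-2,5-dimethoxyphenyl)-6-methoxy-4H-chromen-4-one | COc1cc(-c2cc(=O)c3c(O)c(OC)c(O)cc3o2)c(OC)cc1O | target

## Step count and least certain steps

Total step count: 15. Longest linear sequence: 11 steps (steps 1 to 7, then 12 to 15); the ring B branch (steps 8 to 11) has 4 steps.

Step 12 (key step). The crowded nitrile oxide may add to the alkyne too slowly, so that thermal isomerisation to the isocyanate, slow dimerisation or oxidative side reactions of the electron-rich partners take over.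
- Fallback: it sets out from aldehyde 9 and alkyne 17 and joins the same two carbons by carbonyl addition.
- Deprotonation of 17 (n-BuLi, THF, −78 °C) and addition to 9 should give the propargylic alcohol 1-[2,4-bis(benzyloxy)-3-methoxy-6-(methoxymethoxy)phenyl]-3-[4-(benzyloxy)-2,5-dimethoxyphenyl]prop-2-yn-1-ol F1.
- MnO2 in CH2Cl2 should oxidise it to the ynone 1-[2,4-bis(benzyloxy)-3-methoxy-6-(methoxymethoxy)phenyl]-3-[4-(benzyloxy)-2,5-dimethoxyphenyl]prop-2-yn-1-one F2.
- HCl in MeOH at rt should remove the acetal to give the hydroxy ynone 1-[2,4-bis(benzyloxy)-6-hydroxy-3-methoxyphenyl]-3-[4-(benzyloxy)-2,5-dimethoxyphenyl]prop-2-yn-1-one F3.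
- Et2NH in EtOH should add to the triple bond in conjugate fashion and let the phenol close the six-membered ring with loss of the amine, returning to the route at 22.

Step 6. n-BuLi may remove a benzylic proton of a benzyl ether instead of the ring proton, and the resulting carbanion would undergo Wittig rearrangement.
- Fallback: it sets out from phenol 6 and uses electrophilic instead of organolithium chemistry.
- Magnesium-mediated ortho-formylation (MgCl2, Et3N, paraformaldehyde, MeCN, reflux) should give 2,4-bis(benzyloxy)-6-hydroxy-3-methoxybenzaldehyde F4.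
- O-alkylation with MOMCl and iPr2NEt then returns to the route at 9.

Step 14. Hydrolysis of the nitrogen may lag behind ring closure, so that the material rests as a ring-closed 4-iminium salt. Forcing acid could then erode the benzyl ether on the C5 oxygen before closure and so loosen the regiocontrol.
- Fallback: it sets out from 20 and separates the two events.
- Buffered hydrolysis that the acetal tolerates (aq. AcOH, THF, rt to 40 °C) should give 1-[2,4-bis(benzyloxy)-3-methoxy-6-(methoxymethoxy)phenyl]-3-[4-(benzyloxy)-2,5-dimethoxyphenyl]propane-1,3-dione F5, which no longer contains nitrogen.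
- HCl in MeOH then removes the acetal and cyclodehydrates the diketone, returning to the route at 22.

Step 15. Over-reduction of the C2–C3 double bond to the flavanone may compete with removal of the last benzyl ether.
- Fallback: it sets out from 22 and replaces reduction by Lewis-acid cleavage.
- BCl3 with pentamethylbenzene as cation scavenger in CH2Cl2 at −78 °C should remove the three benzyl groups without touching the methyl ethers, returning to the route at 23.

## Further compounds

F1 | step 12 | 1-[2,4-bis(benzyloxy)-3-methoxy-6-(methoxymethoxy)phenyl]-3-[4-(benzyloxy)-2,5-dimethoxyphenyl]prop-2-yn-1-ol (racemic) | COCOc1cc(OCc2ccccc2)c(OC)c(OCc2ccccc2)c1C(O)C#Cc1cc(OC)c(OCc2ccccc2)cc1OC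
F2 | step 12 | 1-[2,4-bis(benzyloxy)-3-methoxy-6-(methoxymethoxy)phenyl]-3-[4-(benzyloxy)-2,5-dimethoxyphenyl]prop-2-yn-1-one | COCOc1cc(OCc2ccccc2)c(OC)c(OCc2ccccc2)c1C(=O)C#Cc1cc(OC)c(OCc2ccccc2)cc1OC
F3 | step 12 | 1-[2,4-bis(benzyloxy)-6-hydroxy-3-methoxyphenyl]-3-[4-(benzyloxy)-2,5-dimethoxyphenyl]prop-2-yn-1-one | COc1c(OCc2ccccc2)cc(O)c(C(=O)C#Cc2cc(OC)c(OCc3ccccc3)cc2OC)c1OCc1ccccc1
F4 | step 6 | 2,4-bis(benzyloxy)-6-hydroxy-3-methoxybenzaldehyde | COc1c(OCc2ccccc2)cc(O)c(C=O)c1OCc1ccccc1
F5 | step 14 | 1-[2,4-bis(benzyloxy)-3-methoxy-6-(methoxymethoxy)phenyl]-3-[4-(benzyloxy)-2,5-dimethoxyphenyl]propane-1,3-dione | COCOc1cc(OCc2ccccc2)c(OC)c(OCc2ccccc2)c1C(=O)CC(=O)c1cc(OC)c(OCc2ccccc2)cc1OC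
F0 | step 15 | none | none
A1 | alternative 1 | methyl 3-methoxy-3-[1-methoxy-4-oxo-2-(propan-2-yloxy)cyclobut-2-en-1-yl]prop-2-enoate (racemic, alkene geometry not fixed) | COC(=O)C=C(OC)C1(OC)C(OC(C)C)=CC1=O
A2 | alternative 1 | methyl 6-hydroxy-2,3-dimethoxy-4-(propan-2-yloxy)benzoate | COC(=O)c1c(O)cc(OC(C)C)c(OC)c1OC
A3 | alternative 2 | methyl 4-{6-[4-(benzyloxy)-2,5-dimethoxyphenyl]-4-oxo-4H-pyran-2-yl}-2-methoxy-3-oxobutanoate (racemic) | COC(=O)C(OC)C(=O)Cc1cc(=O)cc(-c2cc(OC)c(OCc3ccccc3)cc2OC)o1
A4 | alternative 2 | 2-[4-(benzyloxy)-2,5-dimethoxyphenyl]-5,7-dihydroxy-6-methoxy-4H-chromen-4-one | COc1cc(-c2cc(=O)c3c(O)c(OC)c(O)cc3o2)c(OC)cc1OCc1ccccc1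
A5 | alternative 3 | 1-[2-bromo-5-methoxy-4,6-bis(methoxymethoxy)phenyl]-3-[4-(benzyloxy)-2,5-dimethoxyphenyl]propane-1,3-dione | COCOc1cc(Br)c(C(=O)CC(=O)c2cc(OC)c(OCc3ccccc3)cc2OC)c(OCOC)c1OC
A6 | alternative 3 | 2-[4-(benzyloxy)-2,5-dimethoxyphenyl]-6-methoxy-5,7-bis(methoxymethoxy)-4H-chromen-4-one | COCOc1cc2oc(-c3cc(OC)c(OCc4ccccc4)cc3OC)cc(=O)c2c(OCOC)c1OC
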